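**Plan**

- Rings: A is the terminal pyrrole, B the methoxy-bearing ring, C the pyrrole that carries the chain. Cs is the spiro carbon (C2 of ring B), Ca the CH between Cs and ring C, Cb the next CH, which carries the heptamethylene bridge.
- Retrosynthesis: the cage is opened at two bonds at once, Ca–Cb and Cs–O of the tetrahydropyran. This leaves a planar tripyrrole in which Ca is the meso carbon, Cb is C8 of an undecyl chain on ring C and the oxygen is a hydroxyl on C10.
- Enabling feature: an electrophilic azafulvene meso carbon next to a charge-stabilising ring B, a chain C–H at C8, and a hydroxyl 1,3 to C8. One hydrogen abstraction can therefore close both rings.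
- Further cuts: the meso C=C (condensation) into a methoxybipyrrole aldehyde (ring A–ring B bond by Suzuki coupling) and a 2-(10-hydroxyundecyl)pyrrole, itself cut at pyrrole C2–chain C1 (hydroboration/B-alkyl Suzuki coupling) and at C8–C9 (Grignard opening of an epoxide).
- Forward: chain C8–C9, then ring C–chain, bipyrrole in parallel, condensation to the linear prodiginine, and last the 12-membered pyrrolophane and the tetrahydropyran in one enzymatic oxidation.
- Stereochemistry: C10 (S) comes from (S)-propylene oxide and is never touched. Ca (S), Cb (S) and Cs (R) arise in the last step under control of the oxygenase pocket, with the C10 carbinol as the matched handle.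

Key step: step 7

Assumption: the oxygenase MarG is available as a recombinant Streptomyces venezuelae strain carrying marG (synthetic gene, standard cloning); it is the catalyst of the last step, its preparation is not counted as a step, and tert-butyl 2-bromopyrrole-1-carboxylate is bought as its stabilised cold solution.

Step 1
Reactants: 1 4-methoxy-1,5-dihydro-2H-pyrrol-2-one (4-methoxy-3-pyrrolin-2-one)
Product: 2 (Z)-N-[(5-bromo-3-methoxy-2H-pyrrol-2-ylidene)methyl]-N-ethylethanamine
Conditions: POBr3 (2.5 equiv), HCONEt2 (3 equiv), CHCl3 then CH2Cl2, 0 °C to 40 °C; aq. NaOH to pH 8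
Reagents that add atoms: N,N-diethylformamide, CCN(CC)C=O; phosphorus oxybromide, O=P(Br)(Br)Br
Why: Vilsmeier–Haack haloformylation: the bromoiminium salt from HCONEt2 and POBr3 attacks C5 of the hydroxypyrrole tautomer of the lactam while the lactam oxygen is exchanged for bromine, and neutralisation should leave the stable vinylogous amidine with the NEt2 group turned away from the methoxy group.

Step 2
Reactants: 2 (Z)-N-[(5-bromo-3-methoxy-2H-pyrrol-2-ylidene)methyl]-N-ethylethanamine; 3 [1-(tert-butoxycarbonyl)-1H-pyrrol-2-yl]boronic acid
Product: 6 4-methoxy-1H,1'H-2,2'-bipyrrole-5-carbaldehyde, via Boc bipyrrole enamine 4 (not isolated), via free bipyrrole enamine 5 (not isolated)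
Conditions: Pd(PPh3)4 (5 mol %), Na2CO3 (3 equiv), 1,4-dioxane/H2O 9:1, 90 °C; then H2O, aq. HCl to pH 7, rt
Reagents that add atoms: water, O
Why: Suzuki–Miyaura coupling at the imidoyl-type C–Br bond, after which the hot aqueous carbonate should cleave the activated N-Boc group of the pyrrole and the aminomethylene azafulvene should hydrolyse on neutral aqueous work-up, because this restores the aromatic pyrrole-2-carbaldehyde.

Step 3
Reactants: 7 8-bromooct-1-ene; 8 (2S)-2-methyloxirane ((S)-propylene oxide)
Product: 10 (2S)-undec-10-en-2-ol, via oct-7-en-1-ylmagnesium bromide 9 (not isolated)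
Conditions: Mg, THF, 40 °C; then CuI (10 mol %), 8, THF, −30 °C to 0 °C; aq. NH4Cl
Reagents that add atoms: none
Why: Copper-catalysed Grignard opening of a terminal epoxide: the organocopper species attacks the unsubstituted CH2 carbon in an SN2 manner, so no bond at the stereocentre is broken and the S configuration of 8 should reappear unchanged in the S carbinol (the later chain C10).

Step 4
Reactants: 10 (2S)-undec-10-en-2-ol; 11 tert-butyl 2-bromo-1H-pyrrole-1-carboxylate
Product: 13 tert-butyl 2-[(10S)-10-hydroxyundecyl]-1H-pyrrole-1-carboxylate, via alkylborane borinate 12 (not isolated)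
Conditions: 9-BBN (2.2 equiv), THF, 0 °C to rt; then aq. K3PO4 (3 M), 11, PdCl2(dppf) (5 mol %), DMF, 50 °C
Reagents that add atoms: none
Why: Hydroboration followed by B-alkyl Suzuki–Miyaura coupling: 9-BBN places boron on the terminal carbon (the second equivalent ties up the carbinol as a borinate that the aqueous base hydrolyses again), and the primary alkylborate should transfer its chain to the 2-pyrrolylpalladium bromide formed from 11, the wide bite angle of dppf favouring reductive elimination over β-hydride elimination, while the remote carbinol centre keeps its configuration.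

Step 5
Reactants: 13 tert-butyl 2-[(10S)-10-hydroxyundecyl]-1H-pyrrole-1-carboxylate
Product: 14 (2S)-11-(1H-pyrrol-2-yl)undecan-2-ol
Conditions: NaOMe, MeOH/THF, rt
Reagents that add atoms: none
Why: Methanolysis of an N-acyl-azole-type carbamate: the nitrogen lone pair belongs to the aromatic sextet, so the Boc carbonyl is unusually electrophilic and methoxide should remove it at room temperature as tert-butyl methyl carbonate without touching the secondary alcohol or its stereocentre.

Step 6
Reactants: 6 4-methoxy-1H,1'H-2,2'-bipyrrole-5-carbaldehyde; 14 (2S)-11-(1H-pyrrol-2-yl)undecan-2-ol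
Product: 15 (S)-23-hydroxyundecylprodiginine [(2S)-11-(5-{(Z)-[3-methoxy-5-(1H-pyrrol-2-yl)-2H-pyrrol-2-ylidene]methyl}-1H-pyrrol-2-yl)undecan-2-ol]
Conditions: HCl (cat.), MeOH, rt, Ar, dark; then aq. NaHCO3 wash (free base)
Reagents that add atoms: none
Why: Acid-catalysed dipyrrin condensation, the standard way to assemble prodiginines: the free α-position of the 2-alkylpyrrole attacks the protonated formyl group of 6 and loss of water should give the conjugated azafulvene as the Z isomer held by an N–H···N hydrogen bond, the distant carbinol taking no part.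

Step 7
Reactants: 15 (S)-23-hydroxyundecylprodiginine
Product: 16 premarineosin A
Conditions: MarG (Rieske oxygenase with a [2Fe-2S] cluster and a mononuclear non-haem iron site; whole cells of Streptomyces venezuelae expressing marG), air (O2), growth medium pH 7, 15 fed in DMSO, 30 °C, dark; EtOAc extraction at pH 7–8, chromatography on NEt3-deactivated silica
Reagents that add atoms: none
Why: The oxygen-activated non-haem iron centre of MarG removes a hydrogen atom from chain C8 of 15; the secondary radical adds to the electron-poor meso carbon Ca of the azafulvene and closes the pyrrolophane in a 12-exo-trig mode (bond Ca–Cb), the radical now spread over rings B and A passes one electron back to the iron centre, and the C10 hydroxyl traps the cation at Cs in a 6-exo-trig closure of the tetrahydropyran (bond Cs–O), so that 15 loses two hydrogens and O2 ends as water. The reaction type is the Rieske-oxygenase oxidative carbocyclisation known for undecylprodiginine-type pigments, in chemical terms a radical addition to an azafulvene followed by radical-polar crossover and capture by a tethered hydroxyl. Cb and Ca are fixed by the face of the flat meso carbon that the enzyme pocket presents to the C8 radical, which should place the heptamethylene bridge at Cb and ring C at Ca trans to each other on the new six-membered ring. Cs is fixed by the face of the ring-B cation that the pocket turns towards the tethered hydroxyl, the S carbinol centre at C10 being the matched handle that carries the nucleophile and keeps its configuration because none of its bonds is broken. The step needs one methylene group out of nine to react and carbon–carbon bond formation to outrun hydroxyl rebound: binding of the bipyrrole head and of the C10 hydroxyl in the pocket holds C8 at the iron centre, the planar electron-poor tripyrrole π system accepts the radical readily and spreads the positive charge that follows, and the hydroxyl stands 1,3 to C8 so that the second ring should close at once.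

**Compound list**

1 | 4-methoxy-1,5-dihydro-2H-pyrrol-2-one (4-methoxy-3-pyrrolin-2-one) | COC1=CC(=O)NC1 | starting material
2 | (Z)-N-[(5-bromo-3-methoxy-2H-pyrrol-2-ylidene)methyl]-N-ethylethanamine | CCN(CC)/C=C1\N=C(Br)C=C1OC | intermediate
3 | [1-(tert-butoxycarbonyl)-1H-pyrrol-2-yl]boronic acid | CC(C)(C)OC(=O)n1cccc1B(O)O | starting material
4 | Boc bipyrrole enamine, tert-butyl 2-{(2Z)-2-[(diethylamino)methylidene]-3-methoxy-2H-pyrrol-5-yl}-1H-pyrrole-1-carboxylate (not isolated) | CCN(CC)/C=C1\N=C(C=C1OC)c1cccn1C(=O)OC(C)(C)C | intermediate
5 | free bipyrrole enamine, (Z)-N-ethyl-N-{[3-methoxy-5-(1H-pyrrol-2-yl)-2H-pyrrol-2-ylidene]methyl}ethanamine (not isolated) | CCN(CC)/C=C1\N=C(C=C1OC)c1ccc[nH]1 | intermediate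
6 | 4-methoxy-1H,1'H-2,2'-bipyrrole-5-carbaldehyde | COc1cc(-c2ccc[nH]2)[nH]c1C=O | intermediate
7 | 8-bromooct-1-ene | C=CCCCCCCBr | starting material
8 | (2S)-2-methyloxirane ((S)-propylene oxide) | C[C@H]1CO1 | starting material
9 | oct-7-en-1-ylmagnesium bromide (not isolated) | C=CCCCCCC[Mg]Br | intermediate
10 | (2S)-undec-10-en-2-ol | C[C@H](O)CCCCCCCC=C | intermediate
11 | tert-butyl 2-bromo-1H-pyrrole-1-carboxylate | CC(C)(C)OC(=O)n1cccc1Br | starting material
12 | alkylborane borinate, 9-[(10S)-10-(9-borabicyclo[3.3.1]nonan-9-yloxy)undecyl]-9-borabicyclo[3.3.1]nonane (not isolated) | C[C@H](OB1C2CCCC1CCC2)CCCCCCCCCB1C2CCCC1CCC2 | intermediate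
13 | tert-butyl 2-[(10S)-10-hydroxyundecyl]-1H-pyrrole-1-carboxylate | C[C@H](O)CCCCCCCCCc1cccn1C(=O)OC(C)(C)C | intermediate
14 | (2S)-11-(1H-pyrrol-2-yl)undecan-2-ol | C[C@H](O)CCCCCCCCCc1ccc[nH]1 | intermediate
15 | (S)-23-hydroxyundecylprodiginine, (2S)-11-(5-{(Z)-[3-methoxy-5-(1H-pyrrol-2-yl)-2H-pyrrol-2-ylidene]methyl}-1H-pyrrol-2-yl)undecan-2-ol | COC1=CC(c2ccc[nH]2)=N/C1=C\c1ccc(CCCCCCCCC[C@H](C)O)[nH]1 | intermediate
16 | premarineosin A (Cs R, Ca S, Cb S, C10 S; on the tetrahydropyran the methyl group, ring C and the ring-B nitrogen lie on one face, the heptamethylene bridge and ring-B C3 on the other) | COC1=CC(c2ccc[nH]2)=N[C@]12O[C@@H](C)C[C@@H]1CCCCCCCc3ccc([nH]3)[C@H]12 | target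

**Step count**

Total step count: 7 (steps 1–2 bipyrrole branch, steps 3–5 chain branch, steps 6–7 union and cyclisation).
Longest linear sequence: 5 steps (steps 3, 4, 5, 6, 7).

**Steps most likely to fail**

Step 7. The lipophilic pigment may enter the cells slowly, turnover may stay incomplete, and the spiro aminal may reopen through traces of acid or light during isolation. The fallback moves the condensation into the cell. It sets out from 14 and returns to the route at 16. Compound 14 is fed to a Streptomyces strain that carries the marineosin gene cluster with the genes for the monopyrrole chain and the reductase gene marA inactivated. The organism makes the bipyrrole aldehyde itself, its condensing enzyme joins it to the fed pyrrole inside the cell, and MarG cyclises the prodiginine where substrate, enzyme and electron-transfer partners are together. The pathway stops at 16 because the reductase is missing. This fallback makes no new compound (F0).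

Step 4. The labile bromopyrrole may debrominate or decompose before oxidative addition, the Boc group may be lost early so that a pyrrolide slows the coupling, and the alkylpalladium intermediate may undergo β-hydride elimination. The fallback replaces the cross-coupling by acylation of pyrrole and reduction. It sets out from 10 and returns at 14.
- The carbinol of 10 is silylated (TBSCl, imidazole, DMF) to tert-butyldimethyl{[(2S)-undec-10-en-2-yl]oxy}silane F1.
- 9-BBN in THF gives 9-[(10S)-10-(tert-butyldimethylsilyloxy)undecyl]-9-borabicyclo[3.3.1]nonane F2, which is oxidised without isolation (NaOH, H2O2) to (10S)-10-(tert-butyldimethylsilyloxy)undecan-1-ol F3.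
- TEMPO (cat.) and PhI(OAc)2 in MeCN/H2O take this to (10S)-10-(tert-butyldimethylsilyloxy)undecanoic acid F4.
- 2,2'-Dipyridyl disulfide and PPh3 in toluene convert the acid into S-(pyridin-2-yl) (10S)-10-(tert-butyldimethylsilyloxy)undecanethioate F5.
- Pyrrole and MeMgCl in toluene give 1H-pyrrol-1-ylmagnesium chloride F6, which the thioester acylates at C2 at −78 °C to (10S)-10-(tert-butyldimethylsilyloxy)-1-(1H-pyrrol-2-yl)undecan-1-one F7.
- NaBH4 in refluxing 2-propanol reduces the pyrrolyl ketone through its azafulvene to 2-[(10S)-10-(tert-butyldimethylsilyloxy)undecyl]-1H-pyrrole F8.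
- Bu4NF in THF frees 14.

Step 6. The acid may oligomerise the α-free alkylpyrrole, the electron-rich partners may oxidise in air, and the vinylogous-amide aldehyde may react too slowly. The fallback brings ring A in last. It sets out from 2 and 14 and returns at 15.
- The amidine 2 is a masked and more electrophilic aldehyde. In MeOH with AcOH it should condense with 14 at rt, with loss of diethylamine, to the bromodipyrrin (2S)-11-{5-[(Z)-(5-bromo-3-methoxy-2H-pyrrol-2-ylidene)methyl]-1H-pyrrol-2-yl}undecan-2-ol F9.
- Suzuki–Miyaura coupling of F9 with 3 (Pd(PPh3)4, Na2CO3, 1,4-dioxane/H2O, 90 °C) gives tert-butyl 2-{(2Z)-2-({5-[(10S)-10-hydroxyundecyl]-1H-pyrrol-2-yl}methylidene)-3-methoxy-2H-pyrrol-5-yl}-1H-pyrrole-1-carboxylate F10, which is not isolated and loses its Boc group in the hot basic medium to give 15.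

**Further compounds**

F0 | step 7 | none | none
F1 | step 4 | tert-butyldimethyl{[(2S)-undec-10-en-2-yl]oxy}silane | C[C@H](O[Si](C)(C)C(C)(C)C)CCCCCCCC=C
F2 | step 4 | 9-[(10S)-10-(tert-butyldimethylsilyloxy)undecyl]-9-borabicyclo[3.3.1]nonane | C[C@H](O[Si](C)(C)C(C)(C)C)CCCCCCCCCB1C2CCCC1CCC2
F3 | step 4 | (10S)-10-(tert-butyldimethylsilyloxy)undecan-1-ol | C[C@H](O[Si](C)(C)C(C)(C)C)CCCCCCCCCO
F4 | step 4 | (10S)-10-(tert-butyldimethylsilyloxy)undecanoic acid | C[C@H](O[Si](C)(C)C(C)(C)C)CCCCCCCCC(=O)O
F5 | step 4 | S-(pyridin-2-yl) (10S)-10-(tert-butyldimethylsilyloxy)undecanethioate | C[C@H](O[Si](C)(C)C(C)(C)C)CCCCCCCCC(=O)Sc1ccccn1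
F6 | step 4 | 1H-pyrrol-1-ylmagnesium chloride | Cl[Mg]n1cccc1
F7 | step 4 | (10S)-10-(tert-butyldimethylsilyloxy)-1-(1H-pyrrol-2-yl)undecan-1-one | C[C@H](O[Si](C)(C)C(C)(C)C)CCCCCCCCC(=O)c1ccc[nH]1
F8 | step 4 | 2-[(10S)-10-(tert-butyldimethylsilyloxy)undecyl]-1H-pyrrole | C[C@H](O[Si](C)(C)C(C)(C)C)CCCCCCCCCc1ccc[nH]1
F9 | step 6 | (2S)-11-{5-[(Z)-(5-bromo-3-methoxy-2H-pyrrol-2-ylidene)methyl]-1H-pyrrol-2-yl}undecan-2-ol | COC1=CC(Br)=N/C1=C\c1ccc(CCCCCCCCC[C@H](C)O)[nH]1
F10 | step 6 | tert-butyl 2-{(2Z)-2-({5-[(10S)-10-hydroxyundecyl]-1H-pyrrol-2-yl}methylidene)-3-methoxy-2H-pyrrol-5-yl}-1H-pyrrole-1-carboxylate | COC1=CC(c2cccn2C(=O)OC(C)(C)C)=N/C1=C\c1ccc(CCCCCCCCC[C@H](C)O)[nH]1
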